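**Retrosynthetic overview**
- The target is EGCG-(4β→8)-EGCG whose lower galloyl 3-oxygen is also bonded to C2' of the upper ring B. The last operations are closure of this diaryl ether (upper ring-B o-quinone plus lower galloyl phenol) and hydrogenolysis.
- Key C–C disconnection: the interflavan C4–C8 bond, made with inverted polarity. C4 of the upper unit reacts as a benzylic carbon nucleophile on nickel (from a C4 bromide) and C8 of the lower ring A as the electrophile (aryl iodide), so two carbon electrophiles are joined reductively; 4β is set anti to the 3-O-galloyl group.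
- Upper unit: EGCG octaacetate brominated at C4 (C2 and C3 come from the natural product).
- Lower unit: penta-O-benzyl-EGC esterified with a gallic acid carrying one masked phenol, then iodinated at C8.
- Ring order: rings A, B and C of both flavan units are bought intact; the only ring built is the 16-membered macrocycle, closed after the C4–C8 bond.

Assumption: (−)-EGC and (−)-EGCG are bought as the natural (2R,3R) tea catechins; "upper" means the C4-linked flavan unit and "lower" the C8-linked one, with ordinary flavan numbering.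

**Route**

Step 1
Reactants: 1 methyl gallate
Product: 2 methyl 3,4-O-(diphenylmethylene)gallate (methyl 7-hydroxy-2,2-diphenyl-1,3-benzodioxole-5-carboxylate)
Conditions: Ph2CCl2 (1.2 equiv), neat, 170 °C, 15 min
Reagents that add atoms: dichlorodiphenylmethane, ClC(Cl)(c1ccccc1)c1ccccc1
Why: ketal formation between the geminal dichloride and two adjacent phenols gives a 1,3-benzodioxole that can only span a vicinal pair, so exactly one gallate hydroxyl stays free and no stereocentre is involved.

Step 2
Reactants: 2 methyl 3,4-O-(diphenylmethylene)gallate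
Product: 5 3-O-acetyl-4,5-O-(diphenylmethylene)gallic acid, via disodium phenoxide carboxylate 3 (not isolated), via sodium acetoxybenzoate 4 (not isolated)
Conditions: NaOH (3 equiv), 1,4-dioxane–H2O, 60 °C; then Ac2O, 0 °C; then HCl (aq) to pH 2, 0 °C
Reagents that add atoms: sodium hydroxide, [Na+].[OH-]; acetic anhydride, CC(=O)OC(C)=O
Why: ester saponification followed by Schotten–Baumann O-acetylation of the phenoxide in the same alkaline flask and acidification, the ketal being stable to base and to brief cold acid.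

Step 3
Reactants: 6 (−)-epigallocatechin
Product: 7 (2R,3R)-5,7,3',4',5'-penta-O-benzylepigallocatechin (3-OH free)
Conditions: BnBr (5.5 equiv), K2CO3, DMF, 0 → 25 °C, argon
Reagents that add atoms: benzyl bromide, BrCc1ccccc1
Why: Williamson etherification of the five phenoxides, the aliphatic 3-OH not being deprotonated by K2CO3, so C2 and C3 keep their configuration.

Step 4
Reactants: 7 (2R,3R)-5,7,3',4',5'-penta-O-benzylepigallocatechin; 5 3-O-acetyl-4,5-O-(diphenylmethylene)gallic acid
Product: 8 (2R,3R)-5,7,3',4',5'-penta-O-benzylepigallocatechin 3-O-[3-O-acetyl-4,5-O-(diphenylmethylene)gallate]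
Conditions: DCC (1.5 equiv), DMAP (0.2 equiv), CH2Cl2, 25 °C
Reagents that add atoms: none
Why: Steglich esterification acylates the axial 3-OH on oxygen, so the C3–O bond is never broken and C3 keeps its configuration.

Step 5
Reactants: 8 lower-unit ester
Product: 9 8-iodo derivative of 8 (lower ring A: 5,7-dibenzyloxy-8-iodo)
Conditions: NIS (1.05 equiv), CH2Cl2, −20 → 0 °C, dark
Reagents that add atoms: N-iodosuccinimide, O=C1CCC(=O)N1I
Why: electrophilic aromatic iodination goes to C8 of the 5,7-dibenzyloxy ring A, the most nucleophilic carbon and the usual site of halogenation in benzylated flavan-3-ols, with no change at any stereocentre.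

Step 6
Reactants: 10 (−)-epigallocatechin 3-O-gallate (EGCG)
Product: 11 EGCG octaacetate
Conditions: Ac2O, pyridine, DMAP (cat.), 25 °C
Reagents that add atoms: acetic anhydride, CC(=O)OC(C)=O
Why: exhaustive O-acetylation of the eight phenols by nucleophilic acyl-transfer catalysis, which also switches off ring A toward nuclear bromination in the next step.

Step 7
Reactants: 11 EGCG octaacetate
Product: 12 4β-bromo-EGCG octaacetate (2,3-cis-3,4-trans; the minor 4α epimer is carried along)
Conditions: NBS (1.1 equiv), AIBN (cat.), PhCF3, 80 °C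
Reagents that add atoms: N-bromosuccinimide, O=C1CCC(=O)N1Br
Why: Wohl–Ziegler radical bromination takes a C4 methylene hydrogen (benzylic to ring A, whereas the tertiary C2–H is shielded by ring B and the 3-ester) and bromine enters mainly trans to the 3-O-galloyl group, although either C4 epimer serves because step 8 passes through the planar radical.

Step 8
Reactants: 12 4β-bromo-EGCG octaacetate; 9 8-iodo lower unit
Product: 13 (4β→8)-linked dimer: EGCG octaacetate (upper; 2R,3R,4R) bonded from C4 to C8 of lower unit 8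
Conditions: NiBr2(MeOCH2CH2OMe) (20 mol %), 4,4'-di-tert-butyl-2,2'-bipyridine (24 mol %), Mn powder (3 equiv), DMA, 25 °C, slow addition of 12 (1.5 equiv)
Reagents that add atoms: none
Why: Proposed new method: a nickel-catalysed reductive cross-electrophile coupling (known for secondary benzylic halides with aryl iodides, here extended to a flavan C4 bromide and a 2,6-dioxygenated aryl iodide) in which zerovalent nickel inserts into the C8–I bond of 9, bromine-atom abstraction from 12 gives the planar C4 benzylic radical so that both C4 epimers converge, the aryl–nickel species captures this radical on the β face (anti to the axial 3-O-galloyl group and the 2-aryl ring) and reductive elimination from trivalent nickel makes the C4–C8 bond with the 4β (4R, 3,4-trans) configuration, so that C4, which normally reacts as a cation, serves as the carbon nucleophile and the normally nucleophilic C8 as the electrophile.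

Step 9
Reactants: 13 protected dimer
Product: 14 nonaphenol (13 with all nine acetyl groups removed: upper unit fully free; lower galloyl 3-OH free)
Conditions: NH4OAc (2 equiv), MeOH–THF (degassed), 25 °C, argon
Reagents that add atoms: none
Why: chemoselective transesterification (methanolysis) of the nine aryl acetates, which are far better acyl donors than the two secondary-alkyl gallate esters, leaving benzyl ethers, the ketal and all stereocentres untouched.

Step 10
Reactants: 14 nonaphenol
Product: 16 macrocyclic diaryl ether (target skeleton; five benzyl ethers plus one diphenylmethylene ketal on the lower unit), via ring B hydroxy-o-quinone 15 (not isolated)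
Conditions: o-chloranil (1.0 equiv), MeCN–THF (1 mM), −40 → 0 °C, argon
Reagents that add atoms: none
Why: Proposed new method: o-chloranil dehydrogenates the most electron-rich pyrogallol of 14 (upper ring B) to hydroxy-o-quinone 15, and the single free phenol of the lower galloyl group adds to the quinone carbon ortho to the flavan link (intramolecular oxa-Michael addition, then tautomerisation back to the pyrogallol) to close the 16-membered diaryl ether ring, the closest known reactions being the C2' conjugate addition of thiols to tea-catechin ring-B quinones and phenol-to-o-quinone additions used for diaryl ethers of ellagitannins; no stereocentre is formed and the two ortho carbons of ring B are equivalent.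

Step 11
Reactants: 16 macrocyclic diaryl ether
Product: 17 CNP0601265.1 (target)
Conditions: H2 (1 atm), Pd(OH)2 on carbon, THF–MeOH–H2O, 25 °C
Reagents that add atoms: none
Why: hydrogenolysis cleaves the five benzyl ethers and the diphenylmethylene ketal without touching the esters, the diaryl ether, the interflavan bond or any stereocentre.

**Compound list**

1 | methyl gallate (methyl 3,4,5-trihydroxybenzoate) | COC(=O)c1cc(O)c(O)c(O)c1 | starting material
2 | methyl 3,4-O-(diphenylmethylene)gallate (methyl 7-hydroxy-2,2-diphenyl-1,3-benzodioxole-5-carboxylate) | COC(=O)c1cc(O)c2OC(c3ccccc3)(c3ccccc3)Oc2c1 | intermediate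
3 | disodium 3,4-O-(diphenylmethylene)gallate, phenoxide and carboxylate (not isolated) | [Na+].[Na+].[O-]C(=O)c1cc([O-])c2OC(c3ccccc3)(c3ccccc3)Oc2c1 | intermediate
4 | sodium 3-O-acetyl-4,5-O-(diphenylmethylene)gallate (not isolated) | [Na+].CC(=O)Oc1cc(cc2OC(c3ccccc3)(c3ccccc3)Oc12)C([O-])=O | intermediate
5 | 3-O-acetyl-4,5-O-(diphenylmethylene)gallic acid (7-acetoxy-2,2-diphenyl-1,3-benzodioxole-5-carboxylic acid) | CC(=O)Oc1cc(cc2OC(c3ccccc3)(c3ccccc3)Oc12)C(O)=O | intermediate
6 | (−)-epigallocatechin, (2R,3R)-2-(3,4,5-trihydroxyphenyl)chromane-3,5,7-triol | O[C@@H]1Cc2c(O)cc(O)cc2O[C@@H]1c1cc(O)c(O)c(O)c1 | starting material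
7 | (2R,3R)-5,7,3',4',5'-penta-O-benzylepigallocatechin | O[C@@H]1Cc2c(OCc3ccccc3)cc(OCc3ccccc3)cc2O[C@@H]1c1cc(OCc2ccccc2)c(OCc2ccccc2)c(OCc2ccccc2)c1 | intermediate
8 | (2R,3R)-5,7,3',4',5'-penta-O-benzylepigallocatechin 3-O-[3-O-acetyl-4,5-O-(diphenylmethylene)gallate] | CC(=O)Oc1cc(cc2OC(c3ccccc3)(c3ccccc3)Oc12)C(=O)O[C@@H]1Cc2c(OCc3ccccc3)cc(OCc3ccccc3)cc2O[C@@H]1c1cc(OCc2ccccc2)c(OCc2ccccc2)c(OCc2ccccc2)c1 | intermediate
9 | 8-iodo derivative of 8 | CC(=O)Oc1cc(cc2OC(c3ccccc3)(c3ccccc3)Oc12)C(=O)O[C@@H]1Cc2c(OCc3ccccc3)cc(OCc3ccccc3)c(I)c2O[C@@H]1c1cc(OCc2ccccc2)c(OCc2ccccc2)c(OCc2ccccc2)c1 | intermediate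
10 | (−)-epigallocatechin 3-O-gallate (EGCG), (2R,3R) | O=C(O[C@@H]1Cc2c(O)cc(O)cc2O[C@@H]1c1cc(O)c(O)c(O)c1)c1cc(O)c(O)c(O)c1 | starting material
11 | EGCG octaacetate, (2R,3R) | CC(=O)Oc1cc(cc(OC(C)=O)c1OC(C)=O)C(=O)O[C@@H]1Cc2c(OC(C)=O)cc(OC(C)=O)cc2O[C@@H]1c1cc(OC(C)=O)c(OC(C)=O)c(OC(C)=O)c1 | intermediate
12 | 4β-bromo-EGCG octaacetate, 2,3-cis-3,4-trans (major C4 epimer shown) | CC(=O)Oc1cc(cc(OC(C)=O)c1OC(C)=O)C(=O)O[C@@H]1[C@@H](Br)c2c(OC(C)=O)cc(OC(C)=O)cc2O[C@@H]1c1cc(OC(C)=O)c(OC(C)=O)c(OC(C)=O)c1 | intermediate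
13 | (4β→8)-linked dimer: upper EGCG octaacetate (2R,3R,4R) on C8 of lower unit 8 (2R,3R) | CC(=O)Oc1cc(cc2OC(c3ccccc3)(c3ccccc3)Oc12)C(=O)O[C@@H]1Cc2c(OCc3ccccc3)cc(OCc3ccccc3)c([C@H]4c5c(OC(C)=O)cc(OC(C)=O)cc5O[C@H](c5cc(OC(C)=O)c(OC(C)=O)c(OC(C)=O)c5)[C@@H]4OC(=O)c4cc(OC(C)=O)c(OC(C)=O)c(OC(C)=O)c4)c2O[C@@H]1c1cc(OCc2ccccc2)c(OCc2ccccc2)c(OCc2ccccc2)c1 | intermediate
14 | nonaphenol: 13 without its nine acetyl groups | Oc1cc(cc2OC(c3ccccc3)(c3ccccc3)Oc12)C(=O)O[C@@H]1Cc2c(OCc3ccccc3)cc(OCc3ccccc3)c([C@H]4c5c(O)cc(O)cc5O[C@H](c5cc(O)c(O)c(O)c5)[C@@H]4OC(=O)c4cc(O)c(O)c(O)c4)c2O[C@@H]1c1cc(OCc2ccccc2)c(OCc2ccccc2)c(OCc2ccccc2)c1 | intermediate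
15 | upper ring B hydroxy-o-quinone of 14 (not isolated) | Oc1cc(cc2OC(c3ccccc3)(c3ccccc3)Oc12)C(=O)O[C@@H]1Cc2c(OCc3ccccc3)cc(OCc3ccccc3)c([C@H]4c5c(O)cc(O)cc5O[C@H](C5=CC(=O)C(=O)C(O)=C5)[C@@H]4OC(=O)c4cc(O)c(O)c(O)c4)c2O[C@@H]1c1cc(OCc2ccccc2)c(OCc2ccccc2)c(OCc2ccccc2)c1 | intermediate
16 | macrocyclic diaryl ether: target with lower ring A (5,7) and lower ring B (3',4',5') as benzyl ethers and the lower galloyl 4,5-diol as diphenylmethylene ketal | O=C(O[C@@H]1[C@@H]2c3c(O)cc(O)cc3O[C@@H]1c1cc(O)c(O)c(O)c1Oc1cc(cc4OC(c5ccccc5)(c5ccccc5)Oc14)C(=O)O[C@@H]1Cc3c(OCc4ccccc4)cc(OCc4ccccc4)c2c3O[C@@H]1c1cc(OCc2ccccc2)c(OCc2ccccc2)c(OCc2ccccc2)c1)c1cc(O)c(O)c(O)c1 | intermediate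
17 | CNP0601265.1 | O=C(O[C@@H]1[C@@H]2c3c(O)cc(O)cc3O[C@@H]1c1cc(O)c(O)c(O)c1Oc1cc(cc(O)c1O)C(=O)O[C@@H]1Cc3c(O)cc(O)c2c3O[C@@H]1c1cc(O)c(O)c(O)c1)c1cc(O)c(O)c(O)c1 | target

**Step count and risks**

Total step count: 11. Longest linear sequence: 8 steps (1, 2, 4, 5, 8, 9, 10, 11).

Most likely to fail, first: step 8. The aryl iodide is flanked by two oxygens and the C4 radical sits next to the 5-acetoxy group, so homocoupling of 12, reduction back to 11, or loss of the 3-acyloxy group to a flav-3-ene may win. The fallback gives up the iodide and makes the same bond by polar chemistry. It sets out from 12 and 8 and comes back to the route at 13. AgOSO2CF3 with 2,6-di-tert-butyl-4-methylpyridine in CH2Cl2 at −40 °C ionises the C4–Br bond of 12, the 3-O-galloyl carbonyl bridges the α face as an acyloxonium ion, and C8 of 8 attacks C4 from the β face in a Friedel–Crafts alkylation, giving 13 with the same 4β configuration. This detour makes no compound outside the list (none F0).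

Second: step 10. The oxidant may hit the upper galloyl group or the free upper ring A, and quinone 15 may dimerise or add water before the 16-membered ring closes. The fallback moves the oxidation behind the deprotection. It sets out from 14 and comes back at 17. Hydrogenolysis (H2, Pd(OH)2 on carbon, THF–MeOH) gives the fully free dimer EGCG-(4β→8)-EGCG F2. This is oxidised at high dilution in pH 5.5 acetate buffer with laccase and air, where fast redox exchange among the pyrogallol rings should let the oxidation settle on the one ring-B quinone that has an intramolecular phenol trap; with the lower galloyl group fully free, meta versus para attack is then decided only by the ring geometry.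

Third: step 7. Abstraction of the C2–H (benzylic and next to oxygen), double bromination, or loss of HBr from 12 on heating are possible. The fallback replaces the radical chain by a two-electron benzylic acetoxylation. It sets out from 11 and comes back at 12. Pb(OAc)4 in benzene–AcOH at 60 °C gives 4-acetoxy-EGCG octaacetate F1 (4β major), and HBr in AcOH–CH2Cl2 at 0 °C exchanges the 4-acetoxy group for bromide with help from the neighbouring 3-ester.

Further compounds
F1 | step 7 | 4β-acetoxy-EGCG octaacetate (2,3-cis-3,4-trans, major epimer) | CC(=O)Oc1cc(cc(OC(C)=O)c1OC(C)=O)C(=O)O[C@@H]1[C@@H](OC(C)=O)c2c(OC(C)=O)cc(OC(C)=O)cc2O[C@@H]1c1cc(OC(C)=O)c(OC(C)=O)c(OC(C)=O)c1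
F0 | step 8 | none | none
F2 | step 10 | EGCG-(4β→8)-EGCG, fully free dimer (upper 2R,3R,4R; lower 2R,3R) | O=C(O[C@@H]1Cc2c(O)cc(O)c([C@H]3c4c(O)cc(O)cc4O[C@H](c4cc(O)c(O)c(O)c4)[C@@H]3OC(=O)c3cc(O)c(O)c(O)c3)c2O[C@@H]1c1cc(O)c(O)c(O)c1)c1cc(O)c(O)c(O)c1
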